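**Assumption:** the SMILES has no stereocentres (only gem-dimethyl and tertiary-carbinol carbons), so the target is achiral and no step needs stereocontrol. The structure is built exactly as drawn: a 5,8-dihydroxy A ring with the 3-hydroxy-3-methylbutyl group at C6, and a B ring carrying a 2'-OH and a 4',5'-fused 2,2-dimethylchromene.

## Retrosynthetic overview
1. The C3–C1' isoflavone bond is made last by Suzuki–Miyaura coupling of 3-iodochromone **12** with aryl-Bpin **19**, followed by one global MOM removal.
2. Fragment **12**: the pyranone ring is closed last (enaminone, then I2) on a 2,6-dihydroxyacetophenone. That ketone comes from directed ortho-metalation/acetylation of a tris-MOM 1,2,4-triol, made from benzoquinone by Thiele–Winter acetoxylation. The side chain is added by B-alkyl Suzuki coupling.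
3. Fragment **19**: the pyran ring is formed first (propargyl Claisen/electrocyclisation) on 4-bromoresorcinol, then the phenol is protected and the bromide is borylated.

## Route

**Step 1**
Reactants: 1, 2-methylbut-3-en-2-ol
Product: 2, B-(3-hydroxy-3-methylbutyl)-9-BBN
Conditions: 9-BBN dimer, THF, 0 °C → rt, 3 h
Reagents that add atoms: 9-BBN, B1C2CCCC1CCC2
Why: hydroboration of the terminal alkene puts boron on the terminal carbon (anti-Markovnikov), giving the primary alkylborane for B-alkyl Suzuki coupling; no stereocentre forms.

**Step 2**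
Reactants: 3, p-benzoquinone
Product: 4, 1,2,4-triacetoxybenzene
Conditions: Ac2O, cat. H2SO4, 0 → 25 °C
Reagents that add atoms: acetic anhydride, CC(=O)OC(C)=O
Why: Thiele–Winter acetoxylation is conjugate addition of acetate to the protonated quinone followed by reductive acetylation, which installs the third oxygen; no stereocentre forms.

**Step 3**
Reactants: 4
Product: 5, benzene-1,2,4-triol (crude, used at once)
Conditions: cat. AcCl in MeOH (HCl), reflux, Ar
Reagents that add atoms: none
Why: acid-catalysed methanolysis removes the acetates without base, which would oxidise the electron-rich triol; no stereocentre.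

**Step 4**
Reactants: 5
Product: 6, 1,2,4-tris(methoxymethoxy)benzene
Conditions: MOMCl, i-Pr2NEt, CH2Cl2, 0 °C → rt
Reagents that add atoms: MOMCl, COCCl
Why: O-alkylation gives MOM ethers that survive organolithium, Pd and NIS chemistry and are removed at the end; no stereocentre.

**Step 5**
Reactants: 6
Product: 7, 1-[2,3,6-tris(methoxymethoxy)phenyl]ethan-1-one
Conditions: n-BuLi, THF, −78 → −30 °C; then MeC(O)N(Me)OMe, −78 → 0 °C
Reagents that add atoms: N-methoxy-N-methylacetamide, CC(=O)N(C)OC
Why: directed ortho-metalation occurs at the only C–H flanked by two OMOM groups (cooperative complex-induced proximity effect), and the Weinreb amide stops at the ketone; no stereocentre.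

**Step 6**
Reactants: 7
Product: 8, 1-[5-iodo-2,3,6-tris(methoxymethoxy)phenyl]ethan-1-one
Conditions: NIS, MeCN, rt, dark
Reagents that add atoms: NIS, O=C1CCC(=O)N1I
Why: electrophilic iodination goes to the position ortho to one OMOM and para to another, which is the most activated free site; the acetyl is twisted out of plane by its two ortho OMOM groups and deactivates the ring little.

**Step 7**
Reactants: 8, 2
Product: 9, 1-[5-(3-hydroxy-3-methylbutyl)-2,3,6-tris(methoxymethoxy)phenyl]ethan-1-one
Conditions: PdCl2(dppf), K3PO4, THF/H2O, 65 °C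
Reagents that add atoms: none (the chain comes from 2)
Why: B-alkyl Suzuki–Miyaura (Johnson–Miyaura) coupling of the aryl iodide with the alkyl-9-BBN tolerates the free tertiary alcohol; no stereocentre.

**Step 8**
Reactants: 9
Product: 10, 1-[2,6-dihydroxy-3-(3-hydroxy-3-methylbutyl)-5-(methoxymethoxy)phenyl]ethan-1-one
Conditions: ZnBr2, n-PrSH, CH2Cl2, 0 °C → rt, monitored
Reagents that add atoms: none
Why: the ketone oxygen chelates the Lewis acid together with the two flanking MOM oxygens, so those two ethers cleave faster than the non-chelated third one (chelation-assisted MOM cleavage).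

**Step 9**
Reactants: 10
Product: 11, (E)-3-(dimethylamino)-1-[2,6-dihydroxy-3-(3-hydroxy-3-methylbutyl)-5-(methoxymethoxy)phenyl]prop-2-en-1-one
Conditions: DMF-DMA, toluene, 80 °C
Reagents that add atoms: DMF-DMA, CN(C)C(OC)OC
Why: condensation of the acetyl CH3 with the amide acetal gives the enaminone (the chromone C2–C3 unit); the chelated OH is untouched.

**Step 10**
Reactants: 11
Product: 12, 5-hydroxy-6-(3-hydroxy-3-methylbutyl)-3-iodo-8-(methoxymethoxy)-4H-chromen-4-one
Conditions: I2, CHCl3, rt; then aq. Na2S2O3
Reagents that add atoms: iodine, II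
Why: iodination of the enaminone α-carbon, then oxa-Michael ring closure and loss of Me2NH (iodocyclisation). Closure occurs through the unchelated OH flanked by OMOM rather than the chelated OH flanked by the chain, which gives the 8-OMOM/5-OH/6-alkyl pattern; no stereocentre.

**Step 11**
Reactants: 13, resorcinol
Product: 14, 4-bromobenzene-1,3-diol
Conditions: NBS (1.0 equiv), CH2Cl2, −78 °C → rt
Reagents that add atoms: NBS, BrN1C(=O)CCC1=O
Why: electrophilic bromination of resorcinol goes to C4 (ortho to one OH, para to the other).

**Step 12**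
Reactants: 14, 15 (3-chloro-3-methylbut-1-yne)
Product: 16, 2-bromo-5-[(2-methylbut-3-yn-2-yl)oxy]phenol
Conditions: K2CO3, KI (cat.), CuI (cat.), acetone, 50 °C
Reagents that add atoms: none (the alkyne unit comes from 15)
Why: Cu-assisted O-alkylation with the tertiary propargyl chloride occurs at the less hindered OH, the one para to Br.

**Step 13**
Reactants: 16
Product: 17, 6-bromo-2,2-dimethyl-2H-chromen-7-ol
Conditions: PhNEt2, 210 °C, 3 h
Reagents that add atoms: none
Why: propargyl Claisen rearrangement, 1,5-H shift and 6π-oxa-electrocyclisation build the 2,2-dimethylchromene, closing at the free ortho carbon (linear isomer); no stereocentre.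

**Step 14**
Reactants: 17
Product: 18, 6-bromo-7-(methoxymethoxy)-2,2-dimethyl-2H-chromene
Conditions: MOMCl, i-Pr2NEt, CH2Cl2, 0 °C → rt
Reagents that add atoms: MOMCl, COCCl
Why: protects the phenol so it does not interfere with borylation or coupling.

**Step 15**
Reactants: 18
Product: 19, 2-[7-(methoxymethoxy)-2,2-dimethyl-2H-chromen-6-yl]-4,4,5,5-tetramethyl-1,3,2-dioxaborolane
Conditions: B2pin2, PdCl2(dppf), KOAc, dioxane, 85 °C
Reagents that add atoms: bis(pinacolato)diboron, CC1(C)OB(OC1(C)C)B1OC(C)(C)C(C)(C)O1
Why: Miyaura borylation converts the aryl bromide into a stable boronate, and the chromene alkene is inert to these conditions.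

**Step 16**
Reactants: 12, 19
Product: 20, bis-MOM isoflavone
Conditions: Pd(PPh3)4, 2 M aq. Na2CO3, DME, 80 °C, Ar
Reagents that add atoms: none
Why: Suzuki–Miyaura coupling of the electron-poor vinyl iodide at chromone C3 with the aryl boronate forms the C3–C1' bond; no stereocentre.

**Step 17**
Reactants: 20
Product: 21, target
Conditions: 2 M HCl, THF/MeOH (1:1), 40 °C, Ar, degassed, ascorbic acid in work-up
Reagents that add atoms: none
Why: acid hydrolysis of the two aryl MOM acetals (released as CH2O and MeOH) frees the 8-OH and 2'-OH, while the tertiary alcohol, chromene and chromone survive mild acid.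

## Compound list
1 | 2-methylbut-3-en-2-ol | C=CC(C)(C)O | starting material
2 | B-(3-hydroxy-3-methylbutyl)-9-BBN | CC(C)(O)CCB1C2CCCC1CCC2 | intermediate
3 | p-benzoquinone | O=C1C=CC(=O)C=C1 | starting material
4 | 1,2,4-triacetoxybenzene | CC(=O)Oc1ccc(OC(C)=O)c(OC(C)=O)c1 | intermediate
5 | benzene-1,2,4-triol | Oc1ccc(O)c(O)c1 | intermediate
6 | 1,2,4-tris(methoxymethoxy)benzene | COCOc1ccc(OCOC)c(OCOC)c1 | intermediate
7 | 1-[2,3,6-tris(methoxymethoxy)phenyl]ethanone | CC(=O)c1c(OCOC)c(OCOC)ccc1OCOC | intermediate
8 | 1-[5-iodo-2,3,6-tris(methoxymethoxy)phenyl]ethanone | CC(=O)c1c(OCOC)c(OCOC)cc(I)c1OCOC | intermediate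
9 | 1-[5-(3-hydroxy-3-methylbutyl)-2,3,6-tris(methoxymethoxy)phenyl]ethanone | CC(=O)c1c(OCOC)c(OCOC)cc(CCC(C)(C)O)c1OCOC | intermediate
10 | 1-[2,6-dihydroxy-3-(3-hydroxy-3-methylbutyl)-5-(methoxymethoxy)phenyl]ethanone | CC(=O)c1c(O)c(OCOC)cc(CCC(C)(C)O)c1O | intermediate
11 | (E)-enaminone from 10 | CN(C)/C=C/C(=O)c1c(O)c(OCOC)cc(CCC(C)(C)O)c1O | intermediate
12 | 5-hydroxy-6-(3-hydroxy-3-methylbutyl)-3-iodo-8-(methoxymethoxy)chromone | O=c1c(I)coc2c(OCOC)cc(CCC(C)(C)O)c(O)c12 | intermediate
13 | resorcinol | Oc1cccc(O)c1 | starting material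
14 | 4-bromobenzene-1,3-diol | Oc1ccc(Br)c(O)c1 | intermediate
15 | 3-chloro-3-methylbut-1-yne | C#CC(C)(C)Cl | starting material
16 | 2-bromo-5-[(2-methylbut-3-yn-2-yl)oxy]phenol | C#CC(C)(C)Oc1ccc(Br)c(O)c1 | intermediate
17 | 6-bromo-2,2-dimethyl-2H-chromen-7-ol | CC1(C)C=Cc2cc(Br)c(O)cc2O1 | intermediate
18 | 6-bromo-7-(methoxymethoxy)-2,2-dimethyl-2H-chromene | CC1(C)C=Cc2cc(Br)c(OCOC)cc2O1 | intermediate
19 | aryl pinacolboronate of 18 | CC1(C)C=Cc2cc(B3OC(C)(C)C(C)(C)O3)c(OCOC)cc2O1 | intermediate
20 | bis-MOM isoflavone | CC(C)(O)CCc1cc(OCOC)c2occ(-c3cc4c(cc3OCOC)OC(C)(C)C=C4)c(=O)c2c1O | intermediate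
21 | target (achiral) | CC(C)(O)CCc1cc(O)c2occ(-c3cc4c(cc3O)OC(C)(C)C=C4)c(=O)c2c1O | target

## Summary
Total steps: 17.
Longest linear sequence: 11 (steps 2–10, 16, 17).

Three steps most likely to fail:
1. **Step 8 (selective MOM removal), with the regiochemistry of the step 10 ring closure.** The third MOM may also be cleaved, or the wrong OH may cyclise.
   Fallback: build the 8-deoxy chromone from resorcinol-derived 2,6-bis(MOM-oxy)acetophenone (bis-MOM resorcinol, directed lithiation/acetylation, iodination, chain coupling, full MOM removal, enaminone, I2). After coupling, install the 8-oxygen by Fremy's salt oxidation to the 5,8-quinone and Na2S2O4 reduction.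
2. **Step 16 (Suzuki coupling).** The ortho-OMOM boronate may protodeboronate, and the hindered iodochromone may couple poorly.
   Fallback: reverse the polarity and use a Negishi coupling. Form the arylzinc from bromide **18** (t-BuLi, ZnCl2) and couple it to **12** with Pd(PPh3)4.
3. **Step 17 (global deprotection).** Acid may damage the chromene or tertiary alcohol, and the free 5,8-hydroquinone is air-sensitive.
   Fallback: switch both MOM groups to SEM ethers (SEMCl in steps 4 and 14) and remove them with TBAF/ethylenediamine under non-acidic conditions.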